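**Plan**

1. Retrosynthesis: the two senecioate C–O bonds are cut last. The side chain is cut between the methylene-bearing carbon and the carbinol carbon (α-alkoxy organolithium plus ring carboxamide, then C=O to C=CH2). The epoxide is cut at its secondary carbon to a tertiary alkoxide and a trans mesylate, and the ring ketone with its α-oxygen goes back to an enol ether. The ring is then cut at CH2–CH(side chain) and at CH(O)–C(CH3)(O) by a retro-[4+2].
2. Enabling feature: on the cyclohexane ring the epoxide oxygen on the methyl-bearing carbon and the sp2 side-chain carbon on the 1,4-related ring carbon are cis. Together they are the O and C=O of a lactone bridge, i.e. O1–C2 of a 6-methyl-2-pyrone, and the acyloxy-bearing ring carbon is pyrone C4. The diene is therefore triacetic acid lactone MOM ether and the two-carbon partner a vinylboronate (boron is an acceptor that is not acidifying and becomes the leaving-group oxygen).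
3. Forward: the [4+2] dearomatises the pyrone and forms the carbocycle as a 2-oxabicyclo[2.2.2]octenone. C–B becomes C–OH and then OMs, and the enol ether is hydroborated. Opening the lactone bridge frees the alkoxide that closes the epoxide ring. The side chain is joined at the former lactone carbonyl, which is methylenated; ring ketone and both esters come last.
4. Stereochemistry: the bridge fixes the cis relation of epoxide oxygen and side chain, and endo addition puts the leaving group trans to that oxygen. A lipase resolution gives the absolute configuration. Hydroboration from the lactone face sets the ring CH–O trans to the side chain. The side-chain carbinol comes from an asymmetric acylstannane reduction and is transferred with retention.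

Key step: step 2

Remark on the chemistry: the cycloaddition is run without chiral control, so 4, 5 and 6 are racemic (SMILES: both enantiomers joined by a dot, the one carried on first); absolute configuration enters in step 4. MOM = methoxymethyl.

**Step 1**
Reactants: 1 4-hydroxy-6-methyl-2H-pyran-2-one (triacetic acid lactone)
Product: 2 4-(methoxymethoxy)-6-methyl-2H-pyran-2-one
Conditions: MOMCl, i-Pr2NEt, CH2Cl2, 0 °C to rt
Reagents that add atoms: chloromethyl methyl ether, COCCl
Why: O-alkylation (Williamson-type etherification) of the acidic vinylogous carboxylic acid hydroxyl by the hard alkoxymethyl chloride should give the 4-alkoxy-2-pyrone, a stable electron-rich diene; no stereocentre is formed.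

**Step 2**
Reactants: 2 4-(methoxymethoxy)-6-methyl-2H-pyran-2-one; 3 4,4,5,5-tetramethyl-2-vinyl-1,3,2-dioxaborolane (vinylboronic acid pinacol ester)
Product: 4 racemic endo cycloadduct 5-(methoxymethoxy)-1-methyl-7-(4,4,5,5-tetramethyl-1,3,2-dioxaborolan-2-yl)-2-oxabicyclo[2.2.2]oct-5-en-3-one (boron on C7 syn to the C5=C6 bridge)
Conditions: 3 (4 equiv), CH2Cl2, BHT (trace), 14 kbar, 40 °C
Reagents that add atoms: none
Why: This is a concerted, asynchronous Diels–Alder reaction of normal electron demand in which the 4-alkoxy-2-pyrone acts as a cyclic, partly aromatic diene (C3=C4–C5=C6) and the vinylboronate, polarised by the vacant boron p orbital, as dienophile, so that the pyrone is dearomatised to a 2-oxabicyclo[2.2.2]oct-5-en-3-one. The closest known reaction types are thermal or high-pressure Diels–Alder additions of 2-pyrones to activated alkenes that keep the CO2 bridge, and Diels–Alder additions of vinylboron dienophiles. The six-membered carbocycle of the target is closed by the suprafacial [4πs+2πs] union (pyrone C6 to CH–B and pyrone C3 to CH2), while the old pyrone ring survives as the lactone bridge. The two bridgehead stereocentres (the quaternary C(CH3)–O carbon and the CH–C=O carbon) are fixed relative to each other by the bridge, which can span only one face of the new ring, and the boron-bearing carbon is set by the endo transition state (boron under C4–C5, away from the lactone bridge); the product is racemic. The step needs regiocontrol, secured by the 4-OMOM donor, which makes C3 the nucleophilic terminus that pairs with the β-carbon of the vinylboronate so that boron ends next to the methyl-bearing bridgehead. It also needs endo selectivity, which should be favoured by secondary overlap with boron, by repulsion between the boronate oxygens and the lactone bridge in the exo mode and by pressure, and retention of the CO2 bridge, secured by working at 40 °C under pressure instead of at the temperatures at which such adducts extrude CO2.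

**Step 3**
Reactants: 4 racemic endo boronate cycloadduct
Product: 6 racemic endo acetate 5-(methoxymethoxy)-1-methyl-3-oxo-2-oxabicyclo[2.2.2]oct-5-en-7-yl acetate, via racemic endo alcohol 5 (not isolated)
Conditions: NaBO3·4H2O, THF/H2O, rt; then Ac2O, pyridine, DMAP (cat.), CH2Cl2, rt
Reagents that add atoms: sodium perborate, [Na+].[O-]OB=O; acetic anhydride, CC(=O)OC(C)=O
Why: Oxidation of the secondary alkylboronic ester (1,2-shift of carbon from boron to oxygen, with retention) should place the hydroxyl in the endo position under weakly basic conditions that spare the bridged lactone and the enol acetal, and DMAP-catalysed acetylation supplies the ester needed for the enzymatic resolution.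

**Step 4**
Reactants: 6 racemic endo acetate
Product: 7 (1R,4R,7R)-7-hydroxy-5-(methoxymethoxy)-1-methyl-2-oxabicyclo[2.2.2]oct-5-en-3-one
Conditions: lipase PS (Burkholderia cepacia, immobilised), n-BuOH, MTBE, 40 °C, to about half conversion; chromatographic separation from the unreacted (7S)-acetate
Reagents that add atoms: none
Why: Lipase-catalysed alcoholysis as a kinetic resolution should cleave only the acetate whose carbinol carbon is (R), as the empirical size rule for secondary carbinols predicts for a centre flanked by a CH2 group and the quaternary bridgehead, so the absolute configuration of all ring stereocentres is fixed here.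

**Step 5**
Reactants: 7 (1R,4R,7R)-alcohol
Product: 8 (1R,4R,7R)-5-(methoxymethoxy)-1-methyl-3-oxo-2-oxabicyclo[2.2.2]oct-5-en-7-yl methanesulfonate
Conditions: MsCl, Et3N, CH2Cl2, 0 °C
Reagents that add atoms: methanesulfonyl chloride, CS(=O)(=O)Cl
Why: Sulfonylation through the sulfene should esterify this hindered secondary alcohol with retention, which installs the leaving group for the later epoxide closure and removes a free hydroxyl that would otherwise steer the borane to the wrong alkene face.

**Step 6**
Reactants: 8 enol ether mesylate
Product: 10 6-hydroxy-5-(methoxymethoxy)-1-methyl-3-oxo-2-oxabicyclo[2.2.2]octan-7-yl methanesulfonate (6-OH syn to the lactone bridge; 5-OMOM and 7-OMs anti to it), via alkylborane 9 (not isolated)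
Conditions: BH3·THF, THF, 0 °C; then NaBO3·4H2O, H2O, 0 °C to rt
Reagents that add atoms: sodium perborate, [Na+].[O-]OB=O
Why: Hydroboration–oxidation of the enol ether should put boron on the oxygen-free alkene carbon and add H and B syn from the face next to the flat lactone bridge, away from the two-carbon bridge carrying the endo mesylate, so the new CH–OMOM centre has its hydrogen on the lactone side and the carbinol forms with retention on oxidation.

**Step 7**
Reactants: 10 hydroxy lactone mesylate
Product: 12 2-hydroxy-N-methoxy-3-(methoxymethoxy)-N,1-dimethyl-7-oxabicyclo[4.1.0]heptane-4-carboxamide (epoxide O, 2-OH and 4-carboxamide on one face; 3-OMOM on the other), via hydroxy mesylate amide 11 (not isolated)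
Conditions: MeNH(OMe)·HCl, i-PrMgCl, THF, −20 to 0 °C; then K2CO3, MeOH, rt
Reagents that add atoms: N,O-dimethylhydroxylamine hydrochloride, CNOC.Cl
Why: Aminolysis of the strained bridged lactone by the magnesium amide should give the Weinreb amide and free the tertiary hydroxyl, whose alkoxide then displaces the trans-diaxial mesylate in an intramolecular SN2 reaction (3-exo-tet, Williamson-type epoxide closure) with inversion, so the epoxide oxygen stays on the face of the carboxamide.

**Step 8**
Reactants: 13 4-methylpent-3-en-1-ol
Product: 14 4-methylpent-3-enal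
Conditions: Dess–Martin periodinane, NaHCO3, CH2Cl2, 0 °C; used without purification
Reagents that add atoms: none
Why: Dess–Martin oxidation under buffered, non-basic conditions should give the β,γ-unsaturated aldehyde without migration of the double bond into conjugation.

**Step 9**
Reactants: 14 4-methylpent-3-enal
Product: 16 4-methyl-1-(tributylstannyl)pent-3-en-1-one, via lithium stannyl alkoxide 15 (not isolated)
Conditions: Bu3SnH, LiN(i-Pr)2, THF, −78 °C; 14, −78 °C; then 1,1'-(azodicarbonyl)dipiperidine, −78 to 0 °C
Reagents that add atoms: tributyltin hydride, CCCC[SnH](CCCC)CCCC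
Why: 1,2-Addition of tributylstannyllithium to the aldehyde followed by hydride transfer from the α-stannyl alkoxide to the azodicarboxamide (an Oppenauer-type oxidation in the same flask) should give the acylstannane without isolation of the labile α-hydroxystannane.

**Step 10**
Reactants: 16 acylstannane
Product: 18 (S)-tributyl[1-(methoxymethoxy)-4-methylpent-3-en-1-yl]stannane, via (S)-hydroxystannane 17 (not isolated)
Conditions: (R)-BINAL-H, Li[AlH(OEt)((R)-1,1'-binaphthalene-2,2'-diolate)], THF, −78 °C; then MOMCl, i-Pr2NEt, CH2Cl2, 0 °C
Reagents that add atoms: chloromethyl methyl ether, COCCl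
Why: Enantioselective hydride reduction of the acylstannane by the binaphthol-modified aluminium hydride, through a six-membered transition state that differentiates the stannyl and alkyl groups, should set the carbinol carbon as (S) (the (S)-reagent is taken instead if the sense proves opposite), and immediate O-alkylation stores it as the configurationally stable MOM ether.

**Step 11**
Reactants: 12 epoxy Weinreb amide; 18 (S)-α-(methoxymethoxy)stannane
Product: 20 (2R)-1-[2-hydroxy-3-(methoxymethoxy)-1-methyl-7-oxabicyclo[4.1.0]heptan-4-yl]-2-(methoxymethoxy)-5-methylhex-4-en-1-one (ring configured as in 12), via α-alkoxy organolithium 19 (not isolated)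
Conditions: 18, n-BuLi, THF, −78 °C; then 12 (pre-treated with LiN(SiMe3)2, THF, −78 °C), −78 °C; aq. NH4Cl
Reagents that add atoms: none
Why: Tin–lithium exchange gives a chelated α-alkoxy organolithium that is configurationally stable at −78 °C and is acylated by the Weinreb amide with retention (Weinreb ketone synthesis, the chelated tetrahedral adduct preventing a second addition), so the side-chain carbinol centre is delivered intact while the ring hydroxyl is masked as its lithium alkoxide.

**Step 12**
Reactants: 20 ketone
Product: 21 3-(methoxymethoxy)-4-[(3R)-3-(methoxymethoxy)-6-methylhepta-1,5-dien-2-yl]-1-methyl-7-oxabicyclo[4.1.0]heptan-2-ol (ring configured as in 12)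
Conditions: Cp2TiMe2 (excess), toluene, 70 °C, dark
Reagents that add atoms: dimethyltitanocene, C[Ti](C)(C1C=CC=C1)C1C=CC=C1
Why: Petasis methylenation through Cp2Ti=CH2 ([2+2] addition to the carbonyl and cycloreversion) is non-basic, so the ketone should become the 1,1-disubstituted alkene without epimerisation of its two α-stereocentres or β-elimination of the ring OMOM group, the free hydroxyl only consuming reagent as a titanium alkoxide.

**Step 13**
Reactants: 21 epoxy alcohol
Product: 22 (1S,3S,4S,6S)-3-(methoxymethoxy)-4-[(3R)-3-(methoxymethoxy)-6-methylhepta-1,5-dien-2-yl]-1-methyl-7-oxabicyclo[4.1.0]heptan-2-one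
Conditions: Dess–Martin periodinane, NaHCO3, CH2Cl2, 0 °C to rt
Reagents that add atoms: none
Why: Dess–Martin oxidation of the only free hydroxyl should give the α,β-epoxy ketone under neutral conditions that leave the epoxide, the acetals and both alkenes untouched, the adjacent CH–OMOM centre being trans to the side chain and therefore already in its more stable configuration.

**Step 14**
Reactants: 22 bis-MOM epoxy ketone
Product: 24 (1S,3S,4S,6S)-3-hydroxy-4-[(3R)-3-hydroxy-6-methylhepta-1,5-dien-2-yl]-1-methyl-7-oxabicyclo[4.1.0]heptan-2-one, via bis-pyridinium salt 23 (not isolated)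
Conditions: TMSOTf, 2,2'-bipyridyl, CH2Cl2, 0 °C; then H2O, rt
Reagents that add atoms: none
Why: Silyl triflate–bipyridyl cleavage of methoxymethyl ethers (acetal exchange to N-alkoxymethyl pyridinium salts, then hydrolysis) works without free protic acid, so both hydroxyls should be released without opening the epoxy ketone or ionising the allylic carbinol.

**Step 15**
Reactants: 24 diol; 25 3-methylbut-2-enoyl chloride (senecioyl chloride)
Product: 26 (1S,3S,4S,6S)-1-methyl-4-[(3R)-6-methyl-3-(3-methylbut-2-enoyloxy)hepta-1,5-dien-2-yl]-2-oxo-7-oxabicyclo[4.1.0]heptan-3-yl 3-methylbut-2-enoate (CNP0140369.1)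
Conditions: 25 (3 equiv), pyridine, DMAP (cat.), CH2Cl2, 0 °C
Reagents that add atoms: none
Why: Acylation of both secondary hydroxyls by the acid chloride under nucleophilic catalysis (esterification) should give the bis-senecioate, pyridine being too weak a base to deconjugate the acyl donor through the vinylketene or to epimerise the α-acyloxy ketone.

**Compound list**

1 | 4-hydroxy-6-methyl-2H-pyran-2-one (triacetic acid lactone) | CC1=CC(O)=CC(=O)O1 | starting material
2 | 4-(methoxymethoxy)-6-methyl-2H-pyran-2-one | COCOC1=CC(=O)OC(C)=C1 | intermediate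
3 | 4,4,5,5-tetramethyl-2-vinyl-1,3,2-dioxaborolane | C=CB1OC(C)(C)C(C)(C)O1 | starting material
4 | racemic 5-(methoxymethoxy)-1-methyl-7-(pinacolboryl)-2-oxabicyclo[2.2.2]oct-5-en-3-one, boron syn to the C5=C6 bridge (endo) | C[C@]12OC(=O)[C@H](C[C@H]1B1OC(C)(C)C(C)(C)O1)C(OCOC)=C2.C[C@@]12OC(=O)[C@@H](C[C@@H]1B1OC(C)(C)C(C)(C)O1)C(OCOC)=C2 | intermediate
5 | racemic 7-hydroxy-5-(methoxymethoxy)-1-methyl-2-oxabicyclo[2.2.2]oct-5-en-3-one, OH syn to the C5=C6 bridge | C[C@]12OC(=O)[C@H](C[C@H]1O)C(OCOC)=C2.C[C@@]12OC(=O)[C@@H](C[C@@H]1O)C(OCOC)=C2 | intermediate (not isolated)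
6 | racemic acetate of 5 | C[C@]12OC(=O)[C@H](C[C@H]1OC(C)=O)C(OCOC)=C2.C[C@@]12OC(=O)[C@@H](C[C@@H]1OC(C)=O)C(OCOC)=C2 | intermediate
7 | (1R,4R,7R)-7-hydroxy-5-(methoxymethoxy)-1-methyl-2-oxabicyclo[2.2.2]oct-5-en-3-one | C[C@]12OC(=O)[C@H](C[C@H]1O)C(OCOC)=C2 | intermediate
8 | (1R,4R,7R)-5-(methoxymethoxy)-1-methyl-3-oxo-2-oxabicyclo[2.2.2]oct-5-en-7-yl methanesulfonate | C[C@]12OC(=O)[C@H](C[C@H]1OS(C)(=O)=O)C(OCOC)=C2 | intermediate
9 | alkylborane from 8: BH2 on C6 syn to the lactone bridge, H on C5 syn to the lactone bridge | C[C@]12OC(=O)[C@H](C[C@H]1OS(C)(=O)=O)[C@H](OCOC)[C@H]2B | intermediate (not isolated)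
10 | 6-hydroxy-5-(methoxymethoxy)-1-methyl-3-oxo-2-oxabicyclo[2.2.2]octan-7-yl methanesulfonate (6-OH syn to the lactone bridge; 5-OMOM and 7-OMs anti to it) | C[C@]12OC(=O)[C@H](C[C@H]1OS(C)(=O)=O)[C@H](OCOC)[C@H]2O | intermediate
11 | 3,4-dihydroxy-N-methoxy-2-(methoxymethoxy)-N,4-dimethyl-5-(methylsulfonyloxy)cyclohexane-1-carboxamide (3-OH and 4-OH cis to the carboxamide; 2-OMOM and 5-OMs trans to it) | CON(C)C(=O)[C@@H]1C[C@@H](OS(C)(=O)=O)[C@](C)(O)[C@H](O)[C@H]1OCOC | intermediate (not isolated)
12 | 2-hydroxy-N-methoxy-3-(methoxymethoxy)-N,1-dimethyl-7-oxabicyclo[4.1.0]heptane-4-carboxamide (epoxide O, 2-OH and carboxamide on one face; 3-OMOM on the other) | CON(C)C(=O)[C@@H]1C[C@@H]2O[C@]2(C)[C@H](O)[C@H]1OCOC | intermediate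
13 | 4-methylpent-3-en-1-ol | CC(C)=CCCO | starting material
14 | 4-methylpent-3-enal | CC(C)=CCC=O | intermediate
15 | lithium 4-methyl-1-(tributylstannyl)pent-3-en-1-olate (racemic) | [Li+].[O-]C(CC=C(C)C)[Sn](CCCC)(CCCC)CCCC | intermediate (not isolated)
16 | 4-methyl-1-(tributylstannyl)pent-3-en-1-one | CCCC[Sn](CCCC)(CCCC)C(=O)CC=C(C)C | intermediate
17 | (S)-4-methyl-1-(tributylstannyl)pent-3-en-1-ol | CCCC[Sn](CCCC)(CCCC)[C@@H](CC=C(C)C)O | intermediate (not isolated)
18 | (S)-tributyl[1-(methoxymethoxy)-4-methylpent-3-en-1-yl]stannane | CCCC[Sn](CCCC)(CCCC)[C@@H](CC=C(C)C)OCOC | intermediate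
19 | (S)-[1-(methoxymethoxy)-4-methylpent-3-en-1-yl]lithium | [Li][C@@H](CC=C(C)C)OCOC | intermediate (not isolated)
20 | (2R)-1-[2-hydroxy-3-(methoxymethoxy)-1-methyl-7-oxabicyclo[4.1.0]heptan-4-yl]-2-(methoxymethoxy)-5-methylhex-4-en-1-one (ring as in 12) | O=C([C@@H](CC=C(C)C)OCOC)[C@@H]1C[C@@H]2O[C@]2(C)[C@H](O)[C@H]1OCOC | intermediate
21 | 3-(methoxymethoxy)-4-[(3R)-3-(methoxymethoxy)-6-methylhepta-1,5-dien-2-yl]-1-methyl-7-oxabicyclo[4.1.0]heptan-2-ol (ring as in 12) | C=C([C@@H](CC=C(C)C)OCOC)[C@@H]1C[C@@H]2O[C@]2(C)[C@H](O)[C@H]1OCOC | intermediate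
22 | (1S,3S,4S,6S)-3-(methoxymethoxy)-4-[(3R)-3-(methoxymethoxy)-6-methylhepta-1,5-dien-2-yl]-1-methyl-7-oxabicyclo[4.1.0]heptan-2-one | C=C([C@@H](CC=C(C)C)OCOC)[C@@H]1C[C@@H]2O[C@]2(C)C(=O)[C@H]1OCOC | intermediate
23 | bis-triflate of 22 in which each OCH2OCH3 has become OCH2–N(+)(2,2'-bipyridin-1-ium) | C=C([C@@H](CC=C(C)C)OC[n+]1ccccc1-c1ccccn1)[C@@H]1C[C@@H]2O[C@]2(C)C(=O)[C@H]1OC[n+]1ccccc1-c1ccccn1.[O-]S(=O)(=O)C(F)(F)F.[O-]S(=O)(=O)C(F)(F)F | intermediate (not isolated)
24 | (1S,3S,4S,6S)-3-hydroxy-4-[(3R)-3-hydroxy-6-methylhepta-1,5-dien-2-yl]-1-methyl-7-oxabicyclo[4.1.0]heptan-2-one | C=C([C@@H](CC=C(C)C)O)[C@@H]1C[C@@H]2O[C@]2(C)C(=O)[C@H]1O | intermediate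
25 | 3-methylbut-2-enoyl chloride | CC(C)=CC(Cl)=O | starting material
26 | (1S,3S,4S,6S)-1-methyl-4-[(3R)-6-methyl-3-(3-methylbut-2-enoyloxy)hepta-1,5-dien-2-yl]-2-oxo-7-oxabicyclo[4.1.0]heptan-3-yl 3-methylbut-2-enoate | C=C([C@@H](CC=C(C)C)OC(=O)C=C(C)C)[C@@H]1C[C@@H]2O[C@]2(C)C(=O)[C@H]1OC(=O)C=C(C)C | target

**Step count**

Total: 15 steps. Longest linear sequence: 12 steps (steps 1–7 and 11–15); the stannane 18 takes 3 steps (8–10).

**Steps most likely to fail**

Step 2. The boronic ester may add too slowly to the partly aromatic pyrone, endo or regiochemical control may erode, or CO2 may be lost if the addition has to be forced. Fallback, setting out from 2 and returning at 5: the boronic ester is replaced by a dialkylvinylborane, 9-vinyl-9-borabicyclo[3.3.1]nonane (toluene, 60 °C, ambient pressure). This is a much stronger acceptor that reacts through a transition state in which boron itself is bonded to the diene terminus and is expected to favour endo addition. The racemic B-alkyl-9-borabicyclononane adduct F1 is oxidised with anhydrous Me3NO (no base) to racemic alcohol 5, which is isolated and acetylated to 6.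

Step 4. The enzyme may fail to turn over the hindered acetate or may discriminate poorly between the enantiomers. Fallback, setting out from 4 and returning at 7: 4 is oxidised (NaBO3·4H2O) to racemic alcohol 5, which is isolated and subjected to a palladium-catalysed aerobic oxidative kinetic resolution (Pd(nbd)Cl2, the sparteine enantiomer that makes the (7S)-alcohol the fast one, O2, toluene, 3 Å sieves, 60 °C). The unwanted enantiomer is dehydrogenated to the diketone (1S,4S)-5-(methoxymethoxy)-1-methyl-2-oxabicyclo[2.2.2]oct-5-ene-3,7-dione F2, and alcohol 7 is left and separated.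

Step 12. The titanium carbene may fail to engage the doubly α-branched ketone, the free hydroxyl may sequester the reagent, or the epoxide may be opened by the titanium alkoxide at 70 °C. Fallback, setting out from 20 and returning at 21: a two-stage Peterson olefination. Me3SiCH2Li with CeCl3 (THF, −78 °C) adds to the ketone without enolising it and gives the β-hydroxysilane F3 (both epimers at the new carbinol carbon converge). KH (THF, 0 °C) then effects syn elimination of silanolate to 21.

**Further compounds**

F1 | step 2 | racemic 7-(9-borabicyclo[3.3.1]nonan-9-yl)-5-(methoxymethoxy)-1-methyl-2-oxabicyclo[2.2.2]oct-5-en-3-one, boron syn to the C5=C6 bridge | C[C@]12OC(=O)[C@H](C[C@H]1B1C3CCCC1CCC3)C(OCOC)=C2.C[C@@]12OC(=O)[C@@H](C[C@@H]1B1C3CCCC1CCC3)C(OCOC)=C2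
F2 | step 4 | (1S,4S)-5-(methoxymethoxy)-1-methyl-2-oxabicyclo[2.2.2]oct-5-ene-3,7-dione | C[C@@]12OC(=O)[C@@H](CC1=O)C(OCOC)=C2
F3 | step 12 | β-hydroxysilane from 20: 2-[2-hydroxy-3-(methoxymethoxy)-1-methyl-7-oxabicyclo[4.1.0]heptan-4-yl]-3-(methoxymethoxy)-6-methyl-1-(trimethylsilyl)hept-5-en-2-ol (either configuration at the new carbinol carbon, other centres as in 20) | C[Si](C)(C)CC(O)([C@@H](CC=C(C)C)OCOC)[C@@H]1C[C@@H]2O[C@]2(C)[C@H](O)[C@H]1OCOC
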